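The flavone is disconnected at C4–C4a and O1–C2, so that the central pyranone ring is fused onto an intact ring A. The feature exploited is the threefold symmetry of the 1,3,5-trioxygenated ring A (O1, C5–OH, C7–OH): free phloroglucinol can be used, since every ring carbon and every hydroxyl is equivalent. In one thermal operation a ring carbon is acylated (C4–C4a) and the adjacent hydroxyl closes onto C2 with loss of water. The partner is an ethyl α-methoxy-β-keto ester that supplies C4, C3 with its methoxy group, and C2 bearing ring B, which already carries the C5' prenyl group and has O3'/O4' tied up as a diphenylmethylene ketal.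

Key step: step 5

Assumption: 3-bromo-4,5-dihydroxybenzaldehyde 1 is taken to be a purchasable catalogue compound; the target has no stereocentre, so no stereocontrol is needed anywhere.

Step 1
Reactants: 1 3-bromo-4,5-dihydroxybenzaldehyde; 2 dichlorodiphenylmethane
Product: 3 7-bromo-2,2-diphenyl-1,3-benzodioxole-5-carbaldehyde
Conditions: 2 (1.5 equiv), K2CO3 (3 equiv), MeCN, 60 °C, N2
Reagents that add atoms: dichlorodiphenylmethane (2), ClC(Cl)(c1ccccc1)c1ccccc1
Why: Williamson-type double O-alkylation of the catechol by the gem-dichloride (diphenylmethylene ketal formation) closes the 1,3-dioxole ring under basic conditions, and placing it before the prenylation means that the chloride released never meets an alkene next to a free phenol.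

Step 2
Reactants: 3 7-bromo-2,2-diphenyl-1,3-benzodioxole-5-carbaldehyde; 4 tributyl(3-methylbut-2-en-1-yl)stannane
Product: 5 7-(3-methylbut-2-en-1-yl)-2,2-diphenyl-1,3-benzodioxole-5-carbaldehyde
Conditions: 4 (1.3 equiv), Pd(PPh3)4 (5 mol %), DMF, 100 °C, Ar
Reagents that add atoms: tributyl(3-methylbut-2-en-1-yl)stannane (4), CCCC[Sn](CCCC)(CCCC)CC=C(C)C
Why: Stille coupling, in which the aryl bromide adds oxidatively to zerovalent palladium, the allylstannane transmetalates and reductive elimination at the unsubstituted allyl terminus gives the linear prenyl arene, while the neutral medium leaves the aldehyde and the ketal alone.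

Step 3
Reactants: 5 7-(3-methylbut-2-en-1-yl)-2,2-diphenyl-1,3-benzodioxole-5-carbaldehyde; 6 ethyl methoxyacetate
Product: 8 ethyl 3-hydroxy-2-methoxy-3-[7-(3-methylbut-2-en-1-yl)-2,2-diphenyl-1,3-benzodioxol-5-yl]propanoate (racemic syn/anti mixture), via lithium ester enolate 7 (not isolated)
Conditions: 6, LiN(SiMe3)2 (1.1 equiv), THF, −78 °C; then 5, −78 °C; AcOH quench
Reagents that add atoms: ethyl methoxyacetate (6), CCOC(=O)COC
Why: Aldol addition of a preformed lithium ester enolate to a non-enolisable aromatic aldehyde; the two new stereocentres (C2 and C3 of the propanoate) are not controlled and form as a racemic syn/anti mixture, which does no harm because C3 becomes a carbonyl in step 4 and C2 becomes sp2 C3 of the chromone in step 5.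

Step 4
Reactants: 8 ethyl 3-hydroxy-2-methoxy-3-[7-(3-methylbut-2-en-1-yl)-2,2-diphenyl-1,3-benzodioxol-5-yl]propanoate
Product: 9 ethyl 2-methoxy-3-[7-(3-methylbut-2-en-1-yl)-2,2-diphenyl-1,3-benzodioxol-5-yl]-3-oxopropanoate (racemic, enolisable)
Conditions: IBX (2-iodoxybenzoic acid, 1.5 equiv), EtOAc, 75 °C
Reagents that add atoms: none
Why: IBX oxidation of the secondary benzylic alcohol by the pentavalent iodine reagent gives the β-keto ester without touching the trisubstituted alkene, the ketal or the ester, and the remaining α-stereocentre stays racemic and enolisable.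

Step 5
Reactants: 9 ethyl 2-methoxy-3-[7-(3-methylbut-2-en-1-yl)-2,2-diphenyl-1,3-benzodioxol-5-yl]-3-oxopropanoate; 10 phloroglucinol (benzene-1,3,5-triol)
Product: 13 5,7-dihydroxy-3-methoxy-2-[7-(3-methylbut-2-en-1-yl)-2,2-diphenyl-1,3-benzodioxol-5-yl]-4H-chromen-4-one, via aroylketene 11 (not isolated), via aryl diketone 12 (not isolated)
Conditions: 10 (anhydrous, 2 equiv), neat melt, 240 °C, Ar stream (EtOH and H2O distil off)
Reagents that add atoms: phloroglucinol (10), Oc1cc(O)cc(O)c1
Why: Above about 200 °C the enol of 9 should expel ethanol to give the aroyl(methoxy)ketene 11, whose ketene carbon acylates one of the three equivalent ring carbons of 10 to give the o-hydroxyaryl 1,3-diketone 12; the adjacent phenol then adds to the aroyl carbonyl (6-exo-trig) and the hemiketal loses water, so that C4–C4a and O1–C2 are made and the pyranone ring is closed in one operation. This is the Mentzer pyrone synthesis, the acid-free thermal counterpart of the Simonis chromone synthesis, which is established for phloroglucinol and aroylacetates. No stereocentre is formed, since the racemic α-carbon of 9 ends as sp2 C3. The selectivity needed is chromone over Pechmann coumarin, and it is secured by the absence of acid, which leaves the ketene carbon as the only electrophile able to attack the ring, while O-acylation is reversible at this temperature and ring acylation followed by aromatising dehydration is not. Regiochemistry on ring A cannot arise because of the threefold symmetry of 10, a second annulation is disfavoured by the deactivating, hydrogen-bonded C4 carbonyl, and the ketal both keeps O4' away from the neighbouring prenyl group (no chroman formation in the melt) and keeps the ring B oxygens from competing as nucleophiles.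

Step 6
Reactants: 13 5,7-dihydroxy-3-methoxy-2-[7-(3-methylbut-2-en-1-yl)-2,2-diphenyl-1,3-benzodioxol-5-yl]-4H-chromen-4-one
Product: 14 uralenol 3-methyl ether, 2-[3,4-dihydroxy-5-(3-methylbut-2-en-1-yl)phenyl]-5,7-dihydroxy-3-methoxy-4H-chromen-4-one
Conditions: AcOH/H2O (4:1), 90 °C, Ar
Reagents that add atoms: none
Why: Acid-catalysed ketal hydrolysis through the diphenyl(aryloxy)methyl cation frees the catechol and benzophenone, while acetic acid is too weak to protonate the trisubstituted alkene at a competitive rate, so the prenyl group, the 3-methoxy group and the chromone should stay intact.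

Compound list
1 | 3-bromo-4,5-dihydroxybenzaldehyde | O=Cc1cc(O)c(O)c(Br)c1 | starting material
2 | dichlorodiphenylmethane | ClC(Cl)(c1ccccc1)c1ccccc1 | starting material
3 | 7-bromo-2,2-diphenyl-1,3-benzodioxole-5-carbaldehyde | O=Cc1cc(Br)c2OC(c3ccccc3)(c3ccccc3)Oc2c1 | intermediate
4 | tributyl(3-methylbut-2-en-1-yl)stannane | CCCC[Sn](CCCC)(CCCC)CC=C(C)C | starting material
5 | 7-(3-methylbut-2-en-1-yl)-2,2-diphenyl-1,3-benzodioxole-5-carbaldehyde | O=Cc1cc(CC=C(C)C)c2OC(c3ccccc3)(c3ccccc3)Oc2c1 | intermediate
6 | ethyl methoxyacetate | CCOC(=O)COC | starting material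
7 | lithium enolate of ethyl methoxyacetate (formed in the flask, not isolated) | CCOC(O[Li])=COC | intermediate
8 | ethyl 3-hydroxy-2-methoxy-3-[7-(3-methylbut-2-en-1-yl)-2,2-diphenyl-1,3-benzodioxol-5-yl]propanoate (racemic syn/anti mixture, both centres uncontrolled) | CCOC(=O)C(OC)C(O)c1cc(CC=C(C)C)c2OC(c3ccccc3)(c3ccccc3)Oc2c1 | intermediate
9 | ethyl 2-methoxy-3-[7-(3-methylbut-2-en-1-yl)-2,2-diphenyl-1,3-benzodioxol-5-yl]-3-oxopropanoate (racemic) | CCOC(=O)C(OC)C(=O)c1cc(CC=C(C)C)c2OC(c3ccccc3)(c3ccccc3)Oc2c1 | intermediate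
10 | phloroglucinol (benzene-1,3,5-triol) | Oc1cc(O)cc(O)c1 | starting material
11 | 2-methoxy-3-[7-(3-methylbut-2-en-1-yl)-2,2-diphenyl-1,3-benzodioxol-5-yl]prop-1-ene-1,3-dione, the aroyl(methoxy)ketene (formed in the flask, not isolated) | COC(=C=O)C(=O)c1cc(CC=C(C)C)c2OC(c3ccccc3)(c3ccccc3)Oc2c1 | intermediate
12 | 2-methoxy-1-[7-(3-methylbut-2-en-1-yl)-2,2-diphenyl-1,3-benzodioxol-5-yl]-3-(2,4,6-trihydroxyphenyl)propane-1,3-dione (formed in the flask, not isolated) | COC(C(=O)c1c(O)cc(O)cc1O)C(=O)c1cc(CC=C(C)C)c2OC(c3ccccc3)(c3ccccc3)Oc2c1 | intermediate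
13 | 5,7-dihydroxy-3-methoxy-2-[7-(3-methylbut-2-en-1-yl)-2,2-diphenyl-1,3-benzodioxol-5-yl]-4H-chromen-4-one | COc1c(-c2cc(CC=C(C)C)c3OC(c4ccccc4)(c4ccccc4)Oc3c2)oc2cc(O)cc(O)c2c1=O | intermediate
14 | uralenol 3-methyl ether, 2-[3,4-dihydroxy-5-(3-methylbut-2-en-1-yl)phenyl]-5,7-dihydroxy-3-methoxy-4H-chromen-4-one (achiral) | COc1c(-c2cc(O)c(O)c(CC=C(C)C)c2)oc2cc(O)cc(O)c2c1=O | target

Total step count: 6
Longest linear sequence: 6 steps (1 → 3 → 5 → 8 → 9 → 13 → 14)

Steps most likely to fail

1. Step 5 (key step). In the melt, keto ester 9 may break down before the ring carbon of 10 is acylated: the water released can hydrolyse and decarboxylate it, and charring or partial ketal exchange with the phenols can set in. The fallback builds the same pyranone ring from the other side by known enolate chemistry; it sets out from aldehyde 5 and comes back at 13. Pinnick oxidation of 5 (NaClO2, NaH2PO4, excess 2-methyl-2-butene, t-BuOH/H2O) should give 7-(3-methylbut-2-en-1-yl)-2,2-diphenyl-1,3-benzodioxole-5-carboxylic acid F1. The neutral chlorinating agent 1-chloro-N,N,2-trimethylprop-1-en-1-amine in CH2Cl2 converts it, without free HCl, into 7-(3-methylbut-2-en-1-yl)-2,2-diphenyl-1,3-benzodioxole-5-carbonyl chloride F2. The commercial ketone 2-methoxy-1-(2,4,6-trihydroxyphenyl)ethanone F3 already holds the C4–C4a bond. It is deprotonated four times with LiN(SiMe3)2 in THF at −78 °C and acylated at its enolate carbon by F2 (Baker–Venkataraman-type diketone synthesis by direct enolate acylation). This makes C2–C3 and delivers diketone 12, here as an isolated compound. Warming 12 in glacial AcOH with NaOAc should close O1–C2 with loss of water and give 13.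

2. Step 2. Oxidative addition at the electron-rich bromide flanked by the ketal oxygen may be slow, so that protodebromination and catalyst decay compete. The allyl group may also be transferred through its substituted terminus, giving the branched 1,1-dimethylallyl isomer. The fallback replaces cross-coupling by alkylation of an aryl–metal species; it sets out from bromide 3 and comes back at 5. The aldehyde is masked with HC(OMe)3 in MeOH and catalytic pyridinium p-toluenesulfonate as 7-bromo-5-(dimethoxymethyl)-2,2-diphenyl-1,3-benzodioxole F4. Bromine–lithium exchange (n-BuLi, THF, −78 °C), transmetalation with CuBr·SMe2 and SN2 alkylation with prenyl bromide should give 5-(dimethoxymethyl)-7-(3-methylbut-2-en-1-yl)-2,2-diphenyl-1,3-benzodioxole F5. Brief treatment with dilute aqueous oxalic acid in THF at room temperature returns aldehyde 5 while the diaryl ketal stays on.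

3. Step 6. Once O4' is set free, acid-promoted addition of this hydroxyl across the neighbouring prenyl double bond (closure to a 2,2-dimethylchroman) may compete with the ketal hydrolysis. The fallback moves the hydrolysis in front of the prenylation; it sets out from bromide 3 and comes back at the target 14.
- Under the conditions of steps 3 to 5, aldol addition of 7 to 3 gives ethyl 3-(7-bromo-2,2-diphenyl-1,3-benzodioxol-5-yl)-3-hydroxy-2-methoxypropanoate F6.
- IBX oxidation gives ethyl 3-(7-bromo-2,2-diphenyl-1,3-benzodioxol-5-yl)-2-methoxy-3-oxopropanoate F7.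
- The melt with 10 gives 2-(7-bromo-2,2-diphenyl-1,3-benzodioxol-5-yl)-5,7-dihydroxy-3-methoxy-4H-chromen-4-one F8.
- Aqueous AcOH at 90 °C then hydrolyses the ketal with no alkene in the molecule and gives 2-(3-bromo-4,5-dihydroxyphenyl)-5,7-dihydroxy-3-methoxy-4H-chromen-4-one F9.
- A final Stille coupling of F9 with 4 (Pd(PPh3)4, DMF, 100 °C, Ar), a reaction that tolerates free phenols, introduces the prenyl group under neutral conditions and gives 14.

Further compounds
F1 | step 5 | 7-(3-methylbut-2-en-1-yl)-2,2-diphenyl-1,3-benzodioxole-5-carboxylic acid | OC(=O)c1cc(CC=C(C)C)c2OC(c3ccccc3)(c3ccccc3)Oc2c1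
F2 | step 5 | 7-(3-methylbut-2-en-1-yl)-2,2-diphenyl-1,3-benzodioxole-5-carbonyl chloride | ClC(=O)c1cc(CC=C(C)C)c2OC(c3ccccc3)(c3ccccc3)Oc2c1
F3 | step 5 | 2-methoxy-1-(2,4,6-trihydroxyphenyl)ethanone | COCC(=O)c1c(O)cc(O)cc1O
F4 | step 2 | 7-bromo-5-(dimethoxymethyl)-2,2-diphenyl-1,3-benzodioxole | COC(OC)c1cc(Br)c2OC(c3ccccc3)(c3ccccc3)Oc2c1
F5 | step 2 | 5-(dimethoxymethyl)-7-(3-methylbut-2-en-1-yl)-2,2-diphenyl-1,3-benzodioxole | COC(OC)c1cc(CC=C(C)C)c2OC(c3ccccc3)(c3ccccc3)Oc2c1
F6 | step 6 | ethyl 3-(7-bromo-2,2-diphenyl-1,3-benzodioxol-5-yl)-3-hydroxy-2-methoxypropanoate (racemic syn/anti mixture) | CCOC(=O)C(OC)C(O)c1cc(Br)c2OC(c3ccccc3)(c3ccccc3)Oc2c1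
F7 | step 6 | ethyl 3-(7-bromo-2,2-diphenyl-1,3-benzodioxol-5-yl)-2-methoxy-3-oxopropanoate (racemic) | CCOC(=O)C(OC)C(=O)c1cc(Br)c2OC(c3ccccc3)(c3ccccc3)Oc2c1
F8 | step 6 | 2-(7-bromo-2,2-diphenyl-1,3-benzodioxol-5-yl)-5,7-dihydroxy-3-methoxy-4H-chromen-4-one | COc1c(-c2cc(Br)c3OC(c4ccccc4)(c4ccccc4)Oc3c2)oc2cc(O)cc(O)c2c1=O
F9 | step 6 | 2-(3-bromo-4,5-dihydroxyphenyl)-5,7-dihydroxy-3-methoxy-4H-chromen-4-one | COc1c(-c2cc(O)c(O)c(Br)c2)oc2cc(O)cc(O)c2c1=O
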